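## Retrosynthetic overview

1. Target ⇐ desilylation and reagent-controlled reduction of the C14 ketone; the hindered tertiary benzoate is made at the start on a cheap tertiary ketol, so no macrolactonisation is needed.
2. Cyclohexene ring (formed last) ⇐ transannular, enantiospecific bromonium cyclisation (C2–C7) of a 20-membered macrocycle, the bromonium coming from a Shi (6R,7R)-epoxide.
3. Macrocycle (formed first) ⇐ ring-closing metathesis at C2=C3; its geometry is irrelevant because this bond becomes the ring alkene.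
4. Key bond C11–C12 ⇐ ketone homoenolate (β-zincio ketone from a cyclopropanol carrying the aryl ester) + enantiopure α-bromo methyl ketone; C10 controls C11.
5. α-Bromo ketone ⇐ geranylacetone by methylenation, allylic oxidation, Sharpless epoxidation, bromide opening and glycol cleavage.

Assumption: terpenoid carbons carry the natural-product numbering (C1 benzylic CH2 to C15 ester-bearing carbon), and (5E)-geranylacetone is bought as the pure E isomer.

## Route

Step 1
Reactants: 1 (5E)-6,10-dimethylundeca-5,9-dien-2-one (geranylacetone)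
Product: 2 (5E)-2,6,10-trimethylundeca-1,5,9-triene
Conditions: MePPh3Br, KOtBu, THF, 0 to 25 °C
Reagents that add atoms: methyltriphenylphosphonium bromide, C[P+](c1ccccc1)(c1ccccc1)c1ccccc1.[Br-]
Why: Wittig methylenation turns the methyl ketone into the C3 isopropenyl group (the later metathesis partner) without touching the trisubstituted alkenes; no stereocenter is formed.

Step 2
Reactants: 2 (5E)-2,6,10-trimethylundeca-1,5,9-triene
Product: 3 (2E,6E)-2,6,10-trimethylundeca-2,6,10-trien-1-ol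
Conditions: SeO2 (0.3 equiv), t-BuOOH, salicylic acid (cat.), CH2Cl2, 25 °C
Reagents that add atoms: tert-butyl hydroperoxide, CC(C)(C)OO
Why: Catalytic SeO2 allylic oxidation (ene reaction then [2,3]-sigmatropic shift) is selective for the (E)-methyl of the terminal trisubstituted alkene and gives the (E)-allylic alcohol.

Step 3
Reactants: 3 (2E,6E)-2,6,10-trimethylundeca-2,6,10-trien-1-ol
Product: 4 [(2S,3S)-3-[(3E)-3,7-dimethylocta-3,7-dien-1-yl]-2-methyloxiran-2-yl]methanol
Conditions: Ti(OiPr)4 (10 mol%), L-(+)-diethyl tartrate (12 mol%), t-BuOOH, 4 Å molecular sieves, CH2Cl2, −20 °C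
Reagents that add atoms: tert-butyl hydroperoxide, CC(C)(C)OO
Why: Sharpless asymmetric epoxidation reacts only at the allylic-alcohol alkene, and L-(+)-tartrate on an (E)-2-methyl-2-alken-1-ol gives the (2S,3S)-epoxide, which fixes the future C10 configuration.

Step 4
Reactants: 4 [(2S,3S)-3-[(3E)-3,7-dimethylocta-3,7-dien-1-yl]-2-methyloxiran-2-yl]methanol
Product: 5 (2S,3R,6E)-3-bromo-2,6,10-trimethylundeca-6,10-diene-1,2-diol
Conditions: Ti(OiPr)4 (1.5 equiv), Et2NH·HBr, CH2Cl2, 0 to 25 °C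
Reagents that add atoms: diethylammonium bromide, CC[NH2+]CC.[Br-]
Why: Titanium-alkoxide-mediated C-3-selective opening of the 2,3-epoxy alcohol delivers bromide to the secondary carbon with SN2 inversion, giving the 10R bromide.

Step 5
Reactants: 5 (2S,3R,6E)-3-bromo-2,6,10-trimethylundeca-6,10-diene-1,2-diol
Product: 6 (3R,6E)-3-bromo-6,10-dimethylundeca-6,10-dien-2-one
Conditions: NaIO4, THF–H2O (pH 7), 0 °C
Reagents that add atoms: none
Why: Periodate glycol cleavage removes the hydroxymethyl carbon as formaldehyde under neutral conditions and unveils the methyl ketone without epimerising the adjacent bromide stereocenter (the epoxide-derived tertiary carbinol is deliberately sacrificed).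

Step 6
Reactants: 7 3-bromo-4-hydroxybenzoic acid
Product: 9 3-bromo-4-[(triisopropylsilyl)oxy]benzoic acid, via bis-silyl ester 8 (not isolated)
Conditions: i-Pr3SiCl (2.2 equiv), imidazole, DMF, 25 °C; then AcOH–THF–H2O, 25 °C
Reagents that add atoms: chlorotriisopropylsilane, CC(C)[Si](Cl)(C(C)C)C(C)C
Why: Exhaustive silylation followed by selective hydrolysis of the labile silyl ester leaves the phenol as a base-stable triisopropylsilyl ether.

Step 7
Reactants: 9 3-bromo-4-[(triisopropylsilyl)oxy]benzoic acid; 10 3-hydroxy-3-methylbutan-2-one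
Product: 12 2-methyl-3-oxobutan-2-yl 3-bromo-4-[(triisopropylsilyl)oxy]benzoate, via acid chloride 11 (not isolated)
Conditions: (COCl)2, DMF (cat.), CH2Cl2, 0 to 25 °C; then 10, Et3N, DMAP, CH2Cl2, 40 °C
Reagents that add atoms: none
Why: DMAP-catalysed acylation of the tertiary α-ketol by the acid chloride installs the hindered tertiary benzoate intermolecularly, and keeping C14 as a ketone blocks acyl migration until the end.

Step 8
Reactants: 12 2-methyl-3-oxobutan-2-yl 3-bromo-4-[(triisopropylsilyl)oxy]benzoate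
Product: 13 2-methyl-3-oxobutan-2-yl 3-(prop-2-en-1-yl)-4-[(triisopropylsilyl)oxy]benzoate
Conditions: Pd(PPh3)4 (5 mol%), allyltributylstannane, toluene, 110 °C
Reagents that add atoms: allyltributylstannane, C=CC[Sn](CCCC)(CCCC)CCCC
Why: Stille cross-coupling with zerovalent palladium is neutral and leaves ketone, ester and silyl ether intact.

Step 9
Reactants: 13 2-methyl-3-oxobutan-2-yl 3-(prop-2-en-1-yl)-4-[(triisopropylsilyl)oxy]benzoate
Product: 16 2-(1-hydroxycyclopropyl)propan-2-yl 3-(prop-2-en-1-yl)-4-[(triisopropylsilyl)oxy]benzoate, via silyl enol ether 14 (not isolated), via siloxycyclopropane 15 (not isolated)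
Conditions: Me3SiOTf, Et3N, CH2Cl2, 0 °C; then Et2Zn, CH2I2, 0 °C; then MeOH, citric acid (cat.), 0 °C
Reagents that add atoms: diiodomethane, ICI
Why: Soft enolisation gives the only possible silyl enol ether, which undergoes Furukawa–Simmons–Smith cyclopropanation much faster than the unactivated allyl group, and mild methanolysis frees the cyclopropanol.

Step 10
Reactants: 16 2-(1-hydroxycyclopropyl)propan-2-yl 3-(prop-2-en-1-yl)-4-[(triisopropylsilyl)oxy]benzoate; 6 (3R,6E)-3-bromo-6,10-dimethylundeca-6,10-dien-2-one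
Product: 18 (6S,7R,10E)-7-bromo-2,6,10,14-tetramethyl-3-oxo-6-[(triethylsilyl)oxy]pentadeca-10,14-dien-2-yl 3-(prop-2-en-1-yl)-4-[(triisopropylsilyl)oxy]benzoate, via zinc homoenolate 17 (not isolated)
Conditions: 16 (2.2 equiv), Et2Zn (1.1 equiv), toluene, 0 to 25 °C; then 6 (1.0 equiv), Et3SiCl, Et2O–CH2Cl2, −20 to 25 °C
Reagents that add atoms: chlorotriethylsilane, CC[Si](Cl)(CC)CC
Why: Proposed new method: the zinc cyclopropoxide from 16 ring-opens to the β-zincio ketone (a ketone homoenolate), which, activated by the chlorosilane as in the known chlorosilane-promoted additions of zinc homoenolates to aldehydes (homo-Reformatsky reaction) and the additions of titanium ester homoenolates to ketones, should add to the strongly electrophilic α-bromo ketone through a Cornforth (polar Felkin–Anh) transition state with C12 approaching anti to the C–Br dipole on the side of H-10, so that the 10R bromide sets 11S and the alkoxide is trapped in situ as the triethylsilyl ether.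

Step 11
Reactants: 18 (6S,7R,10E)-7-bromo-2,6,10,14-tetramethyl-3-oxo-6-[(triethylsilyl)oxy]pentadeca-10,14-dien-2-yl 3-(prop-2-en-1-yl)-4-[(triisopropylsilyl)oxy]benzoate
Product: 19 (6S,7R)-7-bromo-2,6-dimethyl-9-[(2R,3R)-2-methyl-3-(3-methylbut-3-en-1-yl)oxiran-2-yl]-3-oxo-6-[(triethylsilyl)oxy]nonan-2-yl 3-(prop-2-en-1-yl)-4-[(triisopropylsilyl)oxy]benzoate
Conditions: D-fructose-derived Shi ketone (30 mol%), KHSO5 (as 2KHSO5·KHSO4·K2SO4), K2CO3, n-Bu4NHSO4, MeCN–CH2(OMe)2–aqueous buffer (pH 10.5), 0 °C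
Reagents that add atoms: potassium peroxymonosulfate, [K+].[O-]S(=O)(=O)OO
Why: Shi asymmetric epoxidation (chiral dioxirane, spiro transition state) epoxidises the electron-rich trisubstituted C6=C7 alkene in preference to the two terminal alkenes and gives the (6R,7R)-epoxide under catalyst control.

Step 12
Reactants: 19 (6S,7R)-7-bromo-2,6-dimethyl-9-[(2R,3R)-2-methyl-3-(3-methylbut-3-en-1-yl)oxiran-2-yl]-3-oxo-6-[(triethylsilyl)oxy]nonan-2-yl 3-(prop-2-en-1-yl)-4-[(triisopropylsilyl)oxy]benzoate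
Product: 20 macrocyclic epoxy ketone (20-membered lactone; 2E/2Z mixture)
Conditions: second-generation Hoveyda–Grubbs catalyst RuCl2(H2IMes)(=CH-C6H4-2-O-i-Pr) (10 mol%), toluene (1 mM), 80 °C
Reagents that add atoms: none
Why: Ring-closing metathesis of the allyl arene with the 1,1-disubstituted alkene closes the macrocycle as in epothilone-type trisubstituted macrocyclic metathesis, and the E/Z ratio at C2=C3 does not matter because this bond becomes the tetrasubstituted ring alkene.

Step 13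
Reactants: 20 macrocyclic epoxy ketone (20-membered lactone; 2E/2Z mixture)
Product: 22 macrocyclic bromohydrin (6R secondary alcohol; 7S tertiary bromide), via bromo silyl ether 21 (not isolated)
Conditions: Me3SiBr, CH2Cl2, −78 °C; then citric acid, MeOH, 0 °C
Reagents that add atoms: bromotrimethylsilane, C[Si](C)(C)Br
Why: Silyl-activated epoxide opening puts bromide on the tertiary carbon C7 with inversion (7R epoxide carbon to 7S bromide) and leaves C6–O untouched, and mild methanolysis removes only the secondary trimethylsilyl ether.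

Step 14
Reactants: 22 macrocyclic bromohydrin (6R secondary alcohol; 7S tertiary bromide)
Product: 24 bicyclic keto macrolide (6S,7S,10R,11S; 16-membered lactone fused to the bromocyclohexene), via bromo triflate 23 (not isolated)
Conditions: Tf2O, 2,6-di-tert-butyl-4-methylpyridine, CH2Cl2, −78 to −30 °C
Reagents that add atoms: none
Why: Triflation of the only free hydroxyl triggers neighbouring-group displacement by the C7 bromine (inversion at C6, giving 6S) to an enantiopure bromonium ion that the transannular C2=C3 alkene opens at tertiary C7 anti to bromine (giving 7S), an enantiospecific bromonium-initiated cation–olefin cyclisation ended by loss of H-2 to the tetrasubstituted alkene, while the silyl ethers on the phenol and on O-11 block competing ether formation.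

Step 15
Reactants: 24 bicyclic keto macrolide (6S,7S,10R,11S; 16-membered lactone fused to the bromocyclohexene)
Product: 25 bis-silylated bromophycolide G (14S alcohol)
Conditions: (R)-2-methyl-CBS-oxazaborolidine (20 mol%), BH3·SMe2, THF, −20 °C; MeOH quench
Reagents that add atoms: none
Why: Corey–Bakshi–Shibata reduction with the (R)-oxazaborolidine distinguishes the bulky tertiary C15 substituent from the C13 methylene and gives the 14S alcohol under reagent control.

Step 16
Reactants: 25 bis-silylated bromophycolide G (14S alcohol)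
Product: 26 bromophycolide G
Conditions: HF·pyridine, pyridine, THF, 0 to 25 °C
Reagents that add atoms: none
Why: Buffered HF·pyridine cleaves the aryl triisopropylsilyl and tertiary triethylsilyl ethers under non-basic conditions that spare the bromohydrin, the alkyl bromides and the tertiary benzoate next to the free C14 hydroxyl.

## Compound list

1 | (5E)-6,10-dimethylundeca-5,9-dien-2-one (geranylacetone) | CC(=O)CC/C=C(\C)CCC=C(C)C | starting material
2 | (5E)-2,6,10-trimethylundeca-1,5,9-triene | C=C(C)CC/C=C(\C)CCC=C(C)C | intermediate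
3 | (2E,6E)-2,6,10-trimethylundeca-2,6,10-trien-1-ol | C=C(C)CC/C=C(\C)CC/C=C(\C)CO | intermediate
4 | [(2S,3S)-3-[(3E)-3,7-dimethylocta-3,7-dien-1-yl]-2-methyloxiran-2-yl]methanol | C=C(C)CC/C=C(\C)CC[C@@H]1O[C@@]1(C)CO | intermediate
5 | (2S,3R,6E)-3-bromo-2,6,10-trimethylundeca-6,10-diene-1,2-diol | C=C(C)CC/C=C(\C)CC[C@@H](Br)[C@@](C)(O)CO | intermediate
6 | (3R,6E)-3-bromo-6,10-dimethylundeca-6,10-dien-2-one | C=C(C)CC/C=C(\C)CC[C@@H](Br)C(C)=O | intermediate
7 | 3-bromo-4-hydroxybenzoic acid | O=C(O)c1ccc(O)c(Br)c1 | starting material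
8 | triisopropylsilyl 3-bromo-4-[(triisopropylsilyl)oxy]benzoate | CC(C)[Si](C(C)C)(C(C)C)OC(=O)c1ccc(O[Si](C(C)C)(C(C)C)C(C)C)c(Br)c1 | intermediate
9 | 3-bromo-4-[(triisopropylsilyl)oxy]benzoic acid | O=C(O)c1ccc(O[Si](C(C)C)(C(C)C)C(C)C)c(Br)c1 | intermediate
10 | 3-hydroxy-3-methylbutan-2-one | CC(=O)C(C)(C)O | starting material
11 | 3-bromo-4-[(triisopropylsilyl)oxy]benzoyl chloride | O=C(Cl)c1ccc(O[Si](C(C)C)(C(C)C)C(C)C)c(Br)c1 | intermediate
12 | 2-methyl-3-oxobutan-2-yl 3-bromo-4-[(triisopropylsilyl)oxy]benzoate | CC(=O)C(C)(C)OC(=O)c1ccc(O[Si](C(C)C)(C(C)C)C(C)C)c(Br)c1 | intermediate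
13 | 2-methyl-3-oxobutan-2-yl 3-(prop-2-en-1-yl)-4-[(triisopropylsilyl)oxy]benzoate | CC(=O)C(C)(C)OC(=O)c1ccc(O[Si](C(C)C)(C(C)C)C(C)C)c(CC=C)c1 | intermediate
14 | 2-methyl-3-[(trimethylsilyl)oxy]but-3-en-2-yl 3-(prop-2-en-1-yl)-4-[(triisopropylsilyl)oxy]benzoate | C=C(O[Si](C)(C)C)C(C)(C)OC(=O)c1ccc(O[Si](C(C)C)(C(C)C)C(C)C)c(CC=C)c1 | intermediate
15 | 2-{1-[(trimethylsilyl)oxy]cyclopropyl}propan-2-yl 3-(prop-2-en-1-yl)-4-[(triisopropylsilyl)oxy]benzoate | C[Si](C)(C)OC1(CC1)C(C)(C)OC(=O)c2ccc(O[Si](C(C)C)(C(C)C)C(C)C)c(CC=C)c2 | intermediate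
16 | 2-(1-hydroxycyclopropyl)propan-2-yl 3-(prop-2-en-1-yl)-4-[(triisopropylsilyl)oxy]benzoate | OC1(CC1)C(C)(C)OC(=O)c2ccc(O[Si](C(C)C)(C(C)C)C(C)C)c(CC=C)c2 | intermediate
17 | bis{4-methyl-3-oxo-4-[3-(prop-2-en-1-yl)-4-(triisopropylsilyloxy)benzoyloxy]pentyl}zinc (zinc homoenolate) | C=CCc1cc(ccc1O[Si](C(C)C)(C(C)C)C(C)C)C(=O)OC(C)(C)C(=O)CC[Zn]CCC(=O)C(C)(C)OC(=O)c1ccc(O[Si](C(C)C)(C(C)C)C(C)C)c(CC=C)c1 | intermediate
18 | (6S,7R,10E)-7-bromo-2,6,10,14-tetramethyl-3-oxo-6-[(triethylsilyl)oxy]pentadeca-10,14-dien-2-yl 3-(prop-2-en-1-yl)-4-[(triisopropylsilyl)oxy]benzoate | C=CCc1cc(ccc1O[Si](C(C)C)(C(C)C)C(C)C)C(=O)OC(C)(C)C(=O)CC[C@](C)(O[Si](CC)(CC)CC)[C@H](Br)CC/C(C)=C/CCC(C)=C | intermediate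
19 | (6S,7R)-7-bromo-2,6-dimethyl-9-[(2R,3R)-2-methyl-3-(3-methylbut-3-en-1-yl)oxiran-2-yl]-3-oxo-6-[(triethylsilyl)oxy]nonan-2-yl 3-(prop-2-en-1-yl)-4-[(triisopropylsilyl)oxy]benzoate | C=CCc1cc(ccc1O[Si](C(C)C)(C(C)C)C(C)C)C(=O)OC(C)(C)C(=O)CC[C@](C)(O[Si](CC)(CC)CC)[C@H](Br)CC[C@@]2(C)O[C@@H]2CCC(C)=C | intermediate
20 | 20-membered macrolactone, 2E/2Z mixture at C2=C3: (6R,7R)-6,7-epoxide, (10R)-bromide, (11S)-triethylsilyl ether, C14 ketone, phenol triisopropylsilyl ether | CC1=CCc2cc(ccc2O[Si](C(C)C)(C(C)C)C(C)C)C(=O)OC(C)(C)C(=O)CC[C@](C)(O[Si](CC)(CC)CC)[C@H](Br)CC[C@@]2(C)O[C@@H]2CC1 | intermediate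
21 | macrocycle as 20 with (6R)-trimethylsilyloxy and (7S)-bromide in place of the epoxide | CC1=CCc2cc(ccc2O[Si](C(C)C)(C(C)C)C(C)C)C(=O)OC(C)(C)C(=O)CC[C@](C)(O[Si](CC)(CC)CC)[C@H](Br)CC[C@](C)(Br)[C@H](O[Si](C)(C)C)CC1 | intermediate
22 | macrocyclic bromohydrin: (6R)-hydroxyl, (7S)-tertiary bromide, (10R)-bromide, (11S)-triethylsilyl ether, C14 ketone | CC1=CCc2cc(ccc2O[Si](C(C)C)(C(C)C)C(C)C)C(=O)OC(C)(C)C(=O)CC[C@](C)(O[Si](CC)(CC)CC)[C@H](Br)CC[C@](C)(Br)[C@H](O)CC1 | intermediate
23 | macrocycle as 22 with the (6R)-hydroxyl as its trifluoromethanesulfonate | CC1=CCc2cc(ccc2O[Si](C(C)C)(C(C)C)C(C)C)C(=O)OC(C)(C)C(=O)CC[C@](C)(O[Si](CC)(CC)CC)[C@H](Br)CC[C@](C)(Br)[C@H](OS(=O)(=O)C(F)(F)F)CC1 | intermediate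
24 | 14-oxo, 11-O-triethylsilyl, O-aryl-triisopropylsilyl precursor of bromophycolide G (6S,7S,10R,11S) | CC1=C2Cc3cc(ccc3O[Si](C(C)C)(C(C)C)C(C)C)C(=O)OC(C)(C)C(=O)CC[C@](C)(O[Si](CC)(CC)CC)[C@H](Br)CC[C@]2(C)[C@@H](Br)CC1 | intermediate
25 | 11-O-triethylsilyl, O-aryl-triisopropylsilyl bromophycolide G (6S,7S,10R,11S,14S) | CC1=C2Cc3cc(ccc3O[Si](C(C)C)(C(C)C)C(C)C)C(=O)OC(C)(C)[C@@H](O)CC[C@](C)(O[Si](CC)(CC)CC)[C@H](Br)CC[C@]2(C)[C@@H](Br)CC1 | intermediate
26 | bromophycolide G | CC1=C2Cc3cc(ccc3O)C(=O)OC(C)(C)[C@@H](O)CC[C@](C)(O)[C@H](Br)CC[C@]2(C)[C@@H](Br)CC1 | target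

## Step count, risks and fallbacks

Total step count: 16. Longest linear sequence: 12 steps (steps 1–5 and 10–16, from 1); the arene branch (steps 6–9) joins at step 10.

Step 10 is the least certain, because a ketone homoenolate has to add to a ketone and the cyclopropoxide could instead undergo acyl shift or simple protonation. The fallback sets out from 5 and comes back at 18, and it keeps both C10 and C11 from the Sharpless epoxide. The primary hydroxyl of 5 is oxidised (TEMPO, PhI(OAc)2) to (2S,3R,6E)-3-bromo-2-hydroxy-2,6,10-trimethylundeca-6,10-dienal F1. Separately, 13 is taken through its silyl enol ether 14 and N-bromosuccinimide to 4-bromo-2-methyl-3-oxobutan-2-yl 3-(prop-2-en-1-yl)-4-[(triisopropylsilyl)oxy]benzoate F2, and with PPh3 then aqueous NaHCO3 to the acyl ylide 2-methyl-3-oxo-4-(triphenylphosphoranylidene)butan-2-yl 3-(prop-2-en-1-yl)-4-[(triisopropylsilyl)oxy]benzoate F3. Wittig olefination of F1 with F3 gives (4E,6S,7R,10E)-7-bromo-6-hydroxy-2,6,10,14-tetramethyl-3-oxopentadeca-4,10,14-trien-2-yl 3-(prop-2-en-1-yl)-4-[(triisopropylsilyl)oxy]benzoate F4. Conjugate reduction with [(Ph3P)CuH]6 gives (6S,7R,10E)-7-bromo-6-hydroxy-2,6,10,14-tetramethyl-3-oxopentadeca-10,14-dien-2-yl 3-(prop-2-en-1-yl)-4-[(triisopropylsilyl)oxy]benzoate F5, and silylation (Et3SiOTf, 2,6-lutidine) returns to 18.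

Step 14 may fail through elimination of the tertiary bromide, poor transannular capture, or proton loss to the wrong olefin isomer. The fallback sets out from 20 and comes back at 24. Li2NiBr4 in THF opens the epoxide by SN2 attack at the secondary carbon C6 to give the regioisomeric macrocyclic bromohydrin (6S bromide, 7R tertiary alcohol) F6. Its tertiary hydroxyl is then ionised with BF3·OEt2 in (CF3)2CHOH–CH2Cl2; bromine participates anti to the leaving group, so the same bromonium ion forms, and the protic, non-basic medium lets exocyclic or trisubstituted olefin isomers equilibrate to the tetrasubstituted alkene of 24.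

Step 2 is at risk because the extra 1,1-disubstituted alkene of 2 offers competing allylic sites and over-oxidation lowers the yield. The fallback sets out from 1 and comes back at 3. The SeO2/t-BuOOH oxidation is run on geranylacetone itself, giving (5E,9E)-11-hydroxy-6,10-dimethylundeca-5,9-dien-2-one F7, and the ketone is then methylenated with excess Ph3P=CH2 (from MePPh3Br and KOtBu) to reach 3.

Further compounds
F1 | step 10 | (2S,3R,6E)-3-bromo-2-hydroxy-2,6,10-trimethylundeca-6,10-dienal | C=C(C)CC/C=C(\C)CC[C@@H](Br)[C@@](C)(O)C=O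
F2 | step 10 | 4-bromo-2-methyl-3-oxobutan-2-yl 3-(prop-2-en-1-yl)-4-[(triisopropylsilyl)oxy]benzoate | BrCC(=O)C(C)(C)OC(=O)c1ccc(O[Si](C(C)C)(C(C)C)C(C)C)c(CC=C)c1
F3 | step 10 | 2-methyl-3-oxo-4-(triphenylphosphoranylidene)butan-2-yl 3-(prop-2-en-1-yl)-4-[(triisopropylsilyl)oxy]benzoate | O=C(C=P(c1ccccc1)(c1ccccc1)c1ccccc1)C(C)(C)OC(=O)c1ccc(O[Si](C(C)C)(C(C)C)C(C)C)c(CC=C)c1
F4 | step 10 | (4E,6S,7R,10E)-7-bromo-6-hydroxy-2,6,10,14-tetramethyl-3-oxopentadeca-4,10,14-trien-2-yl 3-(prop-2-en-1-yl)-4-[(triisopropylsilyl)oxy]benzoate | C=CCc1cc(ccc1O[Si](C(C)C)(C(C)C)C(C)C)C(=O)OC(C)(C)C(=O)/C=C/[C@](C)(O)[C@H](Br)CC/C(C)=C/CCC(C)=C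
F5 | step 10 | (6S,7R,10E)-7-bromo-6-hydroxy-2,6,10,14-tetramethyl-3-oxopentadeca-10,14-dien-2-yl 3-(prop-2-en-1-yl)-4-[(triisopropylsilyl)oxy]benzoate | C=CCc1cc(ccc1O[Si](C(C)C)(C(C)C)C(C)C)C(=O)OC(C)(C)C(=O)CC[C@](C)(O)[C@H](Br)CC/C(C)=C/CCC(C)=C
F6 | step 14 | macrocycle as 20 with (6S)-bromide and (7R)-tertiary hydroxyl in place of the epoxide | CC1=CCc2cc(ccc2O[Si](C(C)C)(C(C)C)C(C)C)C(=O)OC(C)(C)C(=O)CC[C@](C)(O[Si](CC)(CC)CC)[C@H](Br)CC[C@@](C)(O)[C@@H](Br)CC1
F7 | step 2 | (5E,9E)-11-hydroxy-6,10-dimethylundeca-5,9-dien-2-one | CC(=O)CC/C=C(\C)CC/C=C(\C)CO
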